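**Plan**
- Cuts: the three free acidic groups (ring A 4-OH, ring B 6-OH, ring B CO2H) are first masked as benzyl groups. Ring A is then opened at C1–C2 and C5–C6. The alkynyl ether that results is cut at O–C(sp) and at C(sp)–CO2Me, which leads back to a ring B phenol, trichloroethylene and methyl chloroformate.
- Enabling feature: in ring A the run C2(pentyl)–C3(H)–C4(O)–C5(H) is the C6–C5–C4–C3 diene of a 4-alkoxy-6-pentyl-2-pyrone. The adjacent pair C1(CO2Me)/C6(OAr) is an alkyne with an acceptor on one carbon and a donor on the other. CO2 is the only loss on the way to the arene.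
- Consequence: the diaryl ether oxygen travels on the alkyne, so no C–O coupling is needed at the ring B carbon wedged between pentyl and methoxy.
- Forward order: ring B is bought as olivetol and dressed by formylation, 4-O-methylation, oxidation to the acid, double benzylation, iodination and hydroxylation. Its new phenol becomes the methyl aryloxypropiolate, and the pyrone comes in two steps from triacetic acid lactone. Ring A is formed last, and hydrogenolysis ends the route.
- Stereochemistry: the target has no stereocentre. Only regiochemistry needs control; the matched polarisation of pyrone and alkyne fixes it in the cycloaddition, and para direction fixes it in the iodination.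

Key step: step 11

Remark: the only stereo-elements on the way are the E-configured dichlorovinyl ether and the two transient bridgeheads of the racemic cycloadduct (one enantiomer drawn). The numeral in the trivial name epiphorellic acid 1 belongs to the name and is not a compound number.

**Step 1**
Reactants: 1 4-hydroxy-6-methyl-2H-pyran-2-one (triacetic acid lactone); 2 1-bromobutane
Product: 4 4-hydroxy-6-pentyl-2H-pyran-2-one, via dilithium dianion 3 (not isolated)
Conditions: LiN(iPr)2 (2.3 equiv), THF–DMPU, −78 °C; then 2, −78 °C → rt; aq HCl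
Reagents that add atoms: none
Why: Dianion alkylation: of the two anionic sites of 3, the C6-methylene carbanion formed last is the more basic and nucleophilic, so it takes up the primary bromide by SN2 and the enolate oxygen is reprotonated on work-up.

**Step 2**
Reactants: 4 4-hydroxy-6-pentyl-2H-pyran-2-one
Product: 5 4-(benzyloxy)-6-pentyl-2H-pyran-2-one
Conditions: BnOH, PPh3, DIAD, THF, 0 °C → rt
Reagents that add atoms: benzyl alcohol, OCc1ccccc1
Why: Mitsunobu etherification suits the strongly acidic vinylogous-acid hydroxyl of 4 and gives the 4-O-benzyl ether, whereas base and a benzyl halide would also benzylate the nucleophilic C3.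

**Step 3**
Reactants: 6 olivetol (5-pentylbenzene-1,3-diol)
Product: 8 2,4-dihydroxy-6-pentylbenzaldehyde, via aryl iminium chloride 7 (not isolated)
Conditions: POCl3, DMF, 0 °C → rt; then H2O
Reagents that add atoms: N,N-dimethylformamide, CN(C)C=O; water, O
Why: Vilsmeier-Haack formylation takes place next to the pentyl chain, para to one hydroxyl and ortho to the other, which is the established site for 5-alkylresorcinols, and the iminium salt 7 is hydrolysed on aqueous work-up.

**Step 4**
Reactants: 8 2,4-dihydroxy-6-pentylbenzaldehyde
Product: 9 2-hydroxy-4-methoxy-6-pentylbenzaldehyde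
Conditions: MeI (1.05 equiv), K2CO3 (1.0 equiv), acetone, reflux
Reagents that add atoms: iodomethane, CI
Why: Williamson etherification with one equivalent of base and MeI selects the 4-OH because the 2-OH is hydrogen-bonded to the aldehyde carbonyl and is both less acidic and less nucleophilic.

**Step 5**
Reactants: 9 2-hydroxy-4-methoxy-6-pentylbenzaldehyde
Product: 10 2-hydroxy-4-methoxy-6-pentylbenzoic acid
Conditions: NaClO2, NaH2PO4, 2-methyl-2-butene, t-BuOH–H2O, rt
Reagents that add atoms: sodium chlorite, [Na+].[O-]Cl=O
Why: Pinnick oxidation turns the aldehyde into the acid under mild buffered conditions, and 2-methyl-2-butene traps the HOCl that would otherwise chlorinate the electron-rich ring.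

**Step 6**
Reactants: 10 2-hydroxy-4-methoxy-6-pentylbenzoic acid
Product: 11 benzyl 2-(benzyloxy)-4-methoxy-6-pentylbenzoate
Conditions: BnBr (2.4 equiv), K2CO3, DMF, 60 °C
Reagents that add atoms: benzyl bromide, BrCc1ccccc1
Why: Carboxylate O-alkylation and Williamson etherification of the chelated phenol run in the same flask with excess BnBr, so both groups that must fall in the last step are installed at once.

**Step 7**
Reactants: 11 benzyl 2-(benzyloxy)-4-methoxy-6-pentylbenzoate
Product: 12 benzyl 6-(benzyloxy)-3-iodo-4-methoxy-2-pentylbenzoate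
Conditions: NIS, CF3CO2H (cat.), MeCN, 0 °C → rt
Reagents that add atoms: N-iodosuccinimide, O=C1CCC(=O)N1I
Why: Electrophilic aromatic iodination with acid-activated NIS goes to the one free position that is para to an alkoxy group (the benzyloxy) and ortho to the methoxy, as in the halogenation of 5-alkylresorcinol diethers, and not to the carbon between the two alkoxy groups.

**Step 8**
Reactants: 12 benzyl 6-(benzyloxy)-3-iodo-4-methoxy-2-pentylbenzoate
Product: 15 benzyl 6-(benzyloxy)-3-hydroxy-4-methoxy-2-pentylbenzoate, via arylmagnesium chloride 13 (not isolated), via dimethyl arylboronate 14 (not isolated)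
Conditions: iPrMgCl·LiCl, THF, −20 → 0 °C; B(OMe)3, −20 °C → rt; 30% aq H2O2, 0 °C → rt
Reagents that add atoms: hydrogen peroxide, OO
Why: Iodine-magnesium exchange with iPrMgCl·LiCl is fast enough at low temperature to spare the ester, which is shielded by two ortho substituents, and borylation followed by peroxide oxidation (1,2-shift of the aryl group from boron to oxygen) puts hydroxyl on the same carbon.

**Step 9**
Reactants: 15 benzyl 6-(benzyloxy)-3-hydroxy-4-methoxy-2-pentylbenzoate; 16 trichloroethylene
Product: 18 benzyl 6-(benzyloxy)-3-[(E)-1,2-dichlorovinyloxy]-4-methoxy-2-pentylbenzoate, via dichloroacetylene 17 (not isolated)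
Conditions: 16 (2 equiv), K2CO3, DMF, 70 °C
Reagents that add atoms: none
Why: Base-mediated O-dichlorovinylation of phenols with trichloroethylene: K2CO3 eliminates HCl to give 17 in low concentration, and anti addition of the phenoxide and a proton across it sets the E geometry of 18 while needing little space around the crowded oxygen.

**Step 10**
Reactants: 18 benzyl 6-(benzyloxy)-3-[(E)-1,2-dichlorovinyloxy]-4-methoxy-2-pentylbenzoate; 19 methyl chloroformate
Product: 22 benzyl 6-(benzyloxy)-4-methoxy-3-[(3-methoxy-3-oxoprop-1-yn-1-yl)oxy]-2-pentylbenzoate, via chloroethynyl aryl ether 20 (not isolated), via lithium aryloxyacetylide 21 (not isolated)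
Conditions: n-BuLi (2.05 equiv), THF, −78 °C; then 19, −78 → 0 °C
Reagents that add atoms: none
Why: Dichlorovinyl-ether route to ynol ethers: the first equivalent of n-BuLi eliminates HCl to 20, the second exchanges chlorine for lithium, and acetylide 21 is C-acylated by the chloroformate, all at −78 °C where the benzyl ester flanked by pentyl and benzyloxy should not be attacked.

**Step 11**
Reactants: 5 4-(benzyloxy)-6-pentyl-2H-pyran-2-one; 22 benzyl 6-(benzyloxy)-4-methoxy-3-[(3-methoxy-3-oxoprop-1-yn-1-yl)oxy]-2-pentylbenzoate
Product: 24 benzyl 6-(benzyloxy)-3-[5-(benzyloxy)-2-(methoxycarbonyl)-3-pentylphenoxy]-4-methoxy-2-pentylbenzoate, via bridged bicyclic lactone 23 (not isolated)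
Conditions: 5 (3 equiv), BHT (cat.), 1,2-dichlorobenzene (2 M), Ar, sealed tube, 200 °C
Reagents that add atoms: none
Why: Proposed new method: the 4-alkoxy-2-pyrone acts as an electron-rich diene in a normal-demand, asynchronous concerted [4+2] cycloaddition across its C3 and C6 with the ester-activated alkyne, and the 2-oxabicyclo[2.2.2]octadienone 23 then expels CO2 by retro-[4+2] at the same temperature, which makes the sequence irreversible. The closest known reaction type is the thermal Diels-Alder/decarboxylation of 4-alkoxy-6-alkyl-2-pyrones with propiolates and acetylenedicarboxylates to give benzoates; a 3-aryloxypropiolate has not been shown as the dienophile. Ring A closes by intermolecular [4+2] annulation, with both new sigma bonds (ring A C5–C6 from pyrone C3 to the aryloxy carbon, ring A C1–C2 from the ester-bearing carbon to pyrone C6) formed in the one cycloaddition event. The two bridgehead stereocentres of 23 are transient and vanish on aromatisation, so no stereocontrol is required. The selectivity needed is regiochemical: pyrone C3, the enol-ether beta carbon with the largest HOMO coefficient, pairs with the alkyne carbon beta to the ester, which holds the largest LUMO coefficient, and the bulky aryloxy group then meets the unsubstituted C3–H end instead of the pentyl-bearing C6, so sterics and electronics agree. The aryloxy donor raises the alkyne LUMO, which is answered by excess 5, high concentration and 200 °C, and the aryl ynol ether has no beta hydrogen for retro-ene ketene formation and should tolerate this.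

**Step 12**
Reactants: 24 benzyl 6-(benzyloxy)-3-[5-(benzyloxy)-2-(methoxycarbonyl)-3-pentylphenoxy]-4-methoxy-2-pentylbenzoate
Product: 25 6-hydroxy-3-[5-hydroxy-2-(methoxycarbonyl)-3-pentylphenoxy]-4-methoxy-2-pentylbenzoic acid (epiphorellic acid 1)
Conditions: H2 (1 atm), 10% Pd/C, EtOAc–MeOH, rt
Reagents that add atoms: none
Why: Catalytic hydrogenolysis cleaves the three benzylic C–O bonds (two ethers, one ester) in one operation and leaves the methyl ester, the methyl ether and the diaryl ether untouched.

**Compound list**
1 | 4-hydroxy-6-methyl-2H-pyran-2-one | CC1=CC(O)=CC(=O)O1 | starting material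
2 | 1-bromobutane | CCCCBr | starting material
3 | dilithium salt of the C6-methylene/4-oxide dianion of 1 | [Li+].[Li+].[CH2-]C1=CC([O-])=CC(=O)O1 | intermediate (not isolated)
4 | 4-hydroxy-6-pentyl-2H-pyran-2-one | CCCCCC1=CC(O)=CC(=O)O1 | intermediate
5 | 4-(benzyloxy)-6-pentyl-2H-pyran-2-one | CCCCCC1=CC(OCc2ccccc2)=CC(=O)O1 | intermediate
6 | olivetol | CCCCCc1cc(O)cc(O)c1 | starting material
7 | N-(2,4-dihydroxy-6-pentylbenzylidene)-N-methylmethanaminium chloride | CCCCCc1cc(O)cc(O)c1C=[N+](C)C.[Cl-] | intermediate (not isolated)
8 | 2,4-dihydroxy-6-pentylbenzaldehyde | CCCCCc1cc(O)cc(O)c1C=O | intermediate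
9 | 2-hydroxy-4-methoxy-6-pentylbenzaldehyde | CCCCCc1cc(OC)cc(O)c1C=O | intermediate
10 | 2-hydroxy-4-methoxy-6-pentylbenzoic acid | CCCCCc1cc(OC)cc(O)c1C(=O)O | intermediate
11 | benzyl 2-(benzyloxy)-4-methoxy-6-pentylbenzoate | CCCCCc1cc(OC)cc(OCc2ccccc2)c1C(=O)OCc1ccccc1 | intermediate
12 | benzyl 6-(benzyloxy)-3-iodo-4-methoxy-2-pentylbenzoate | CCCCCc1c(I)c(OC)cc(OCc2ccccc2)c1C(=O)OCc1ccccc1 | intermediate
13 | [4-(benzyloxy)-3-(benzyloxycarbonyl)-6-methoxy-2-pentylphenyl]magnesium chloride | CCCCCc1c([Mg]Cl)c(OC)cc(OCc2ccccc2)c1C(=O)OCc1ccccc1 | intermediate (not isolated)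
14 | dimethyl [4-(benzyloxy)-3-(benzyloxycarbonyl)-6-methoxy-2-pentylphenyl]boronate | CCCCCc1c(B(OC)OC)c(OC)cc(OCc2ccccc2)c1C(=O)OCc1ccccc1 | intermediate (not isolated)
15 | benzyl 6-(benzyloxy)-3-hydroxy-4-methoxy-2-pentylbenzoate | CCCCCc1c(O)c(OC)cc(OCc2ccccc2)c1C(=O)OCc1ccccc1 | intermediate
16 | trichloroethylene | ClC=C(Cl)Cl | starting material
17 | dichloroacetylene | ClC#CCl | intermediate (not isolated)
18 | benzyl 6-(benzyloxy)-3-[(E)-1,2-dichlorovinyloxy]-4-methoxy-2-pentylbenzoate | CCCCCc1c(O/C(Cl)=C\Cl)c(OC)cc(OCc2ccccc2)c1C(=O)OCc1ccccc1 | intermediate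
19 | methyl chloroformate | COC(=O)Cl | starting material
20 | benzyl 6-(benzyloxy)-3-(chloroethynyloxy)-4-methoxy-2-pentylbenzoate | CCCCCc1c(OC#CCl)c(OC)cc(OCc2ccccc2)c1C(=O)OCc1ccccc1 | intermediate (not isolated)
21 | benzyl 6-(benzyloxy)-3-(lithioethynyloxy)-4-methoxy-2-pentylbenzoate | CCCCCc1c(OC#C[Li])c(OC)cc(OCc2ccccc2)c1C(=O)OCc1ccccc1 | intermediate (not isolated)
22 | benzyl 6-(benzyloxy)-4-methoxy-3-[(3-methoxy-3-oxoprop-1-yn-1-yl)oxy]-2-pentylbenzoate | COC(=O)C#COc1c(OC)cc(OCc2ccccc2)c(C(=O)OCc2ccccc2)c1CCCCC | intermediate
23 | methyl 8-(benzyloxy)-5-(ring B aryloxy)-3-oxo-1-pentyl-2-oxabicyclo[2.2.2]octa-5,7-diene-6-carboxylate (racemic, one enantiomer drawn) | CCCCC[C@@]12OC(=O)[C@@H](C(OCc3ccccc3)=C1)C(Oc4c(OC)cc(OCc5ccccc5)c(C(=O)OCc6ccccc6)c4CCCCC)=C2C(=O)OC | intermediate (not isolated)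
24 | benzyl 6-(benzyloxy)-3-[5-(benzyloxy)-2-(methoxycarbonyl)-3-pentylphenoxy]-4-methoxy-2-pentylbenzoate | CCCCCc1cc(OCc2ccccc2)cc(Oc2c(OC)cc(OCc3ccccc3)c(C(=O)OCc3ccccc3)c2CCCCC)c1C(=O)OC | intermediate
25 | 6-hydroxy-3-[5-hydroxy-2-(methoxycarbonyl)-3-pentylphenoxy]-4-methoxy-2-pentylbenzoic acid (epiphorellic acid 1) | CCCCCc1cc(O)cc(Oc2c(OC)cc(O)c(C(=O)O)c2CCCCC)c1C(=O)OC | target

**Step count**
Total step count: 12. Longest linear sequence: 10 (steps 3 to 12, from olivetol 6).

**Steps most likely to fail**

1. Step 11, the one step flagged as a new method.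
   - Risk: the donor on the alkyne may lower its reactivity so far that the ynol ether hydrates, oligomerises or otherwise degrades before cycloaddition. The long time at high temperature may also erode the regiochemical preference.
   - Fallback (known chemistry only): it sets out from phenol 15 and takes ring A as a ready-made arene. Methyl 2,4-dihydroxy-6-pentylbenzoate F1 (purchased) is benzylated at its non-chelated 4-OH (BnBr, K2CO3, acetone) to methyl 4-(benzyloxy)-2-hydroxy-6-pentylbenzoate F2. The remaining phenol is sulfonylated (Tf2O, pyridine, CH2Cl2) to methyl 4-(benzyloxy)-2-pentyl-6-(trifluoromethylsulfonyloxy)benzoate F3.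
   - Return: Buchwald-Hartwig diaryl ether coupling of F3 with 15 (Pd(OAc)2, 2-di-tert-butylphosphino-2',4',6'-triisopropylbiphenyl, K3PO4, toluene, 100 °C) puts the electrophilic role on the ring A carbon. That carbon has only one ortho substituent, an activating ester. The fallback comes back to the route at 24.

2. Step 10.
   - Risk: addition of n-BuLi to the benzyl ester, or deprotonation at a benzylic position, may compete with elimination and chlorine-lithium exchange. The acetylide may also decay before it is acylated.
   - Fallback: it sets out from phenol 15 and uses no organolithium. Methyl propiolate F4 (purchased) is brominated at the terminal carbon (NBS, AgNO3 cat., acetone) to methyl 3-bromopropiolate F5.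
   - Return: the sodium salt of 15 (NaH, THF, −78 °C) is added to F5. The phenoxide attacks the bromine-bearing carbon beta to the ester and the allenolate expels bromide (addition-elimination at the sp carbon). The bulk around the phenoxide oxygen disfavours a second addition. The fallback bypasses 18, 20 and 21 and comes back at 22.

3. Step 8.
   - Risk: iodine-magnesium exchange at an electron-rich carbon flanked on both sides may be slow. Protodeiodination or attack of the Grignard reagent on the ester could then take over.
   - Fallback: it sets out from acid 10 and introduces the oxygen without a halide. Monobenzylation of the carboxylate (BnBr, KHCO3, DMF) gives benzyl 2-hydroxy-4-methoxy-6-pentylbenzoate F6. Elbs persulfate oxidation (K2S2O8, aq KOH, pyridine) places oxygen para to the free phenol as potassium 3-(benzyloxycarbonyl)-4-hydroxy-6-methoxy-2-pentylphenyl sulfate F7.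
   - Return: while the sulfate masks the new oxygen, the original phenol is benzylated (BnBr, K2CO3, DMF) to potassium 4-(benzyloxy)-3-(benzyloxycarbonyl)-6-methoxy-2-pentylphenyl sulfate F8. Warm dilute HCl then hydrolyses the sulfate. The fallback bypasses 11 and 12 and comes back at 15.

**Further compounds**
F1 | step 11 | methyl 2,4-dihydroxy-6-pentylbenzoate (purchased) | CCCCCc1cc(O)cc(O)c1C(=O)OC
F2 | step 11 | methyl 4-(benzyloxy)-2-hydroxy-6-pentylbenzoate | CCCCCc1cc(OCc2ccccc2)cc(O)c1C(=O)OC
F3 | step 11 | methyl 4-(benzyloxy)-2-pentyl-6-(trifluoromethylsulfonyloxy)benzoate | CCCCCc1cc(OCc2ccccc2)cc(OS(=O)(=O)C(F)(F)F)c1C(=O)OC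
F4 | step 10 | methyl propiolate (purchased) | C#CC(=O)OC
F5 | step 10 | methyl 3-bromopropiolate | COC(=O)C#CBr
F6 | step 8 | benzyl 2-hydroxy-4-methoxy-6-pentylbenzoate | CCCCCc1cc(OC)cc(O)c1C(=O)OCc1ccccc1
F7 | step 8 | potassium 3-(benzyloxycarbonyl)-4-hydroxy-6-methoxy-2-pentylphenyl sulfate | CCCCCc1c(OS(=O)(=O)[O-])c(OC)cc(O)c1C(=O)OCc1ccccc1.[K+]
F8 | step 8 | potassium 4-(benzyloxy)-3-(benzyloxycarbonyl)-6-methoxy-2-pentylphenyl sulfate | CCCCCc1c(OS(=O)(=O)[O-])c(OC)cc(OCc2ccccc2)c1C(=O)OCc1ccccc1.[K+]
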